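The carbocycle (C1–C6) is read as a dearomatised phenol. The C1=O/C2=C3 enone flanked by the cis C4,C5-diol is the keto tautomer of the cis-dihydrodiol of a 3-substituted phenol. Toluene dioxygenase adds O2 across C4–C5 of flat, commercial 3-iodophenol, forming both C–O bonds syn and enantioselectively, and tautomerisation gives the enone diol in one operation. Iodine at C3 orients the arene in the enzyme and then carries in the CH2OH carbon. C2 receives the heptenyl chain (from (R)-propylene oxide) by iodination and Stille coupling. C6 receives the acid arm by enolate alkylation, and convex-face reprotonation completes the all-cis C4/C5/C6 array.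

Key step: step 1

Remark: ring atoms are numbered C1 (C=O), C2 (heptenyl), C3 (CH2OH), C4 (OH), C5 (OH), C6 (acid arm); the target is 4R,5S,6R,6′R with C4–OH, C5–OH and the C6 arm on one ring face, the C4 descriptor changes from S to R without change of geometry once iodine is replaced by carbon, and a dehydrogenase-free toluene dioxygenase strain is assumed to be at hand as biocatalyst (TBS = tert-butyldimethylsilyl).

Step 1
Reactants: 1 3-iodophenol
Product: 3 (4S,5S)-4,5-dihydroxy-3-iodocyclohex-2-en-1-one, via (1S,2S)-3-iodocyclohexa-3,5-diene-1,2,5-triol 2 (not isolated)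
Conditions: P. putida UV4 whole cells (toluene dioxygenase), air, glucose, phosphate buffer pH 7.2, 30 °C; EtOAc extraction
Reagents that add atoms: dioxygen, O=O
Why: The Rieske [2Fe–2S]/non-haem iron oxygenase activates O2 with two NADH-derived electrons and transfers both oxygen atoms suprafacially to the C4=C5 bond of 1, giving dienol cis-dihydrodiol 2, whose C1 enol is protonated at C6 to give the conjugated enone 3. The closest known reaction type is the toluene dioxygenase cis-dihydroxylation of halobenzenes to (1S,2S)-cis-dihydrodiols and of meta-substituted phenols to cyclohexenone cis-diols. No ring is closed; two C–O bonds form and the arene becomes the C1–C6 carbocycle with C1=O, C2=C3 and both carbinols in place. C4 and C5 are both set by the enzyme: delivery of the two oxygens from one iron-bound species makes them cis, and binding of the large iodine where the halogen of halobenzenes sits fixes the face, hence 4S,5S. The step needs regioselectivity for the C4–C5 bond (ortho/meta to iodine, remote from OH), which iodine as the larger orienting substituent secures, and it needs the diol to escape rearomatisation, which the dehydrogenase-free strain and the tautomerisation to the enone secure.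

Step 2
Reactants: 3 (4S,5S)-4,5-dihydroxy-3-iodocyclohex-2-en-1-one
Product: 4 (4S,5S)-3-iodo-4,5-(isopropylidenedioxy)cyclohex-2-en-1-one
Conditions: Me2C(OMe)2, PPTS (cat.), acetone, rt
Reagents that add atoms: 2,2-dimethoxypropane, COC(C)(C)OC
Why: Acid-catalysed transketalisation (acetonide formation) is fast for a ring cis-1,2-diol, touches neither stereocentre and builds the cis-fused dioxolane that later shields one face of C6.

Step 3
Reactants: 4 (4S,5S)-3-iodo-4,5-(isopropylidenedioxy)cyclohex-2-en-1-one; 5 (tributylstannyl)methanol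
Product: 6 (4R,5S)-3-(hydroxymethyl)-4,5-(isopropylidenedioxy)cyclohex-2-en-1-one
Conditions: Pd(PPh3)4 (cat.), 1,4-dioxane, 85 °C
Reagents that add atoms: none
Why: In this Migita–Kosugi–Stille coupling the β-iodoenone C3–I bond adds readily to Pd(0) and the hydroxymethyl group of 5 transfers in preference to butyl, under neutral conditions that spare the base-labile β-alkoxy ketone.

Step 4
Reactants: 6 (4R,5S)-3-(hydroxymethyl)-4,5-(isopropylidenedioxy)cyclohex-2-en-1-one
Product: 7 (4R,5S)-3-(hydroxymethyl)-2-iodo-4,5-(isopropylidenedioxy)cyclohex-2-en-1-one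
Conditions: I2, DMAP (cat.), pyridine/CH2Cl2, 0 °C → rt, dark
Reagents that add atoms: iodine, II
Why: Amine-catalysed α-iodination of an enone (Baylis–Hillman-type conjugate addition at C3, iodination at C2, loss of the amine) is known for β-substituted cyclohexenones, DMAP serves as the stronger nucleophile for the substituted C3, and the weak base neither enolises C6 nor touches a stereocentre.

Step 5
Reactants: 8 (4-bromobut-1-yn-1-yl)trimethylsilane; 9 (R)-propylene oxide
Product: 11 (R)-7-(trimethylsilyl)hept-6-yn-2-ol, via [4-(trimethylsilyl)but-3-yn-1-yl]magnesium bromide 10 (not isolated)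
Conditions: Mg, THF, rt → 40 °C; then CuI (cat.), 9, THF, −30 → 0 °C; sat. aq NH4Cl
Reagents that add atoms: none
Why: The copper-catalysed Grignard opening of a terminal epoxide is an SN2 attack at the unsubstituted CH2, so the C–O stereocentre of 9 passes unchanged into 11 as the (R)-carbinol.

Step 6
Reactants: 11 (R)-7-(trimethylsilyl)hept-6-yn-2-ol
Product: 12 (R)-hept-6-yn-2-ol
Conditions: K2CO3 (cat.), MeOH, rt
Reagents that add atoms: none
Why: Base-catalysed methanolysis of the alkynyl C–Si bond (protodesilylation) is selective and leaves the carbinol centre untouched.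

Step 7
Reactants: 12 (R)-hept-6-yn-2-ol
Product: 13 (2R,6E)-7-(tributylstannyl)hept-6-en-2-ol
Conditions: Bu3SnH, Pd2(dba)3 (cat.), Cy3P·HBF4 (cat.), i-Pr2NEt (cat.), CH2Cl2, 0 °C → rt
Reagents that add atoms: tributyltin hydride, CCCC[SnH](CCCC)CCCC
Why: Palladium-catalysed hydrostannation is a syn addition and the bulky PCy3 ligand directs tin to the terminal carbon, so the (E)-1-stannylalkene is expected and the free alcohol is tolerated.

Step 8
Reactants: 7 (4R,5S)-3-(hydroxymethyl)-2-iodo-4,5-(isopropylidenedioxy)cyclohex-2-en-1-one; 13 (2R,6E)-7-(tributylstannyl)hept-6-en-2-ol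
Product: 14 (4R,5S)-2-[(1E,6R)-6-hydroxyhept-1-en-1-yl]-3-(hydroxymethyl)-4,5-(isopropylidenedioxy)cyclohex-2-en-1-one
Conditions: PdCl2(PhCN)2 (cat.), AsPh3 (cat.), CuI (cat.), NMP, rt → 40 °C
Reagents that add atoms: none
Why: Stille coupling of an α-iodoenone with AsPh3/CuI acceleration runs near room temperature with retention of the (E)-alkene geometry and, being neutral, spares the β-alkoxy ketone and both free hydroxyls.

Step 9
Reactants: 14 (4R,5S)-2-[(1E,6R)-6-hydroxyhept-1-en-1-yl]-3-(hydroxymethyl)-4,5-(isopropylidenedioxy)cyclohex-2-en-1-one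
Product: 15 (4R,5S)-2-[(1E,6R)-6-(TBSO)hept-1-en-1-yl]-3-(TBSOCH2)-4,5-(isopropylidenedioxy)cyclohex-2-en-1-one
Conditions: TBSCl, imidazole, DMF, rt
Reagents that add atoms: tert-butyldimethylsilyl chloride, CC(C)(C)[Si](C)(C)Cl
Why: Imidazole-promoted silylation protects the primary allylic and the secondary alcohol in one operation, so that C6–H is the only site that LDA deprotonates in the next step.

Step 10
Reactants: 15 (4R,5S)-2-[(1E,6R)-6-(TBSO)hept-1-en-1-yl]-3-(TBSOCH2)-4,5-(isopropylidenedioxy)cyclohex-2-en-1-one; 16 methyl (E)-4-bromo-2-methylbut-2-enoate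
Product: 18 methyl (2E)-4-{(4R,5S,6S)-2-[(1E,6R)-6-(TBSO)hept-1-enyl]-3-(TBSOCH2)-4,5-(isopropylidenedioxy)-1-oxocyclohex-2-en-6-yl}-2-methylbut-2-enoate (arm trans to C5–O), via lithium cross-conjugated dienolate of 15 (C1–OLi, C1=C6, C2=C3) 17 (not isolated)
Conditions: LDA, THF, −78 °C; DMPU, then 16, −78 → −45 °C; pH 7 buffer
Reagents that add atoms: none
Why: Kinetic α′-deprotonation of the cyclohexenone gives dienolate 17, which displaces the primary allylic bromide (SN2 enolate alkylation) on the convex face of the cis-fused bicycle, anti to the dioxolane, which sets C6 provisionally as 6S while the low temperature keeps β-elimination of the C5 oxygen slow.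

Step 11
Reactants: 18 methyl ester, (4R,5S,6S)
Product: 20 (2E)-4-{(4R,5S,6S)-2-[(1E,6R)-6-(TBSO)hept-1-enyl]-3-(TBSOCH2)-4,5-(isopropylidenedioxy)-1-oxocyclohex-2-en-6-yl}-2-methylbut-2-enoic acid, via the corresponding trimethylstannyl ester 19 (not isolated)
Conditions: Me3SnOH, 1,2-dichloroethane, 70 °C; then cold 0.1 M aq HCl wash
Reagents that add atoms: trimethyltin hydroxide, C[Sn](C)(C)O
Why: Trimethyltin hydroxide ester cleavage works under nearly neutral conditions and so avoids hydroxide-induced E1cB loss of the C5 oxygen, and it is placed before the C6 inversion so that the labile 6R centre never meets heat or base.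

Step 12
Reactants: 20 acid, (4R,5S,6S)
Product: 22 (2E)-4-{(4R,5S,6R)-2-[(1E,6R)-6-(TBSO)hept-1-enyl]-3-(TBSOCH2)-4,5-(isopropylidenedioxy)-1-oxocyclohex-2-en-6-yl}-2-methylbut-2-enoic acid (arm cis to C5–O), via dilithium carboxylate–C1(OLi)=C6 enolate of 20 21 (not isolated)
Conditions: LDA (2.3 equiv), THF, −78 → −40 °C; recool to −78 °C, 2,6-di-tert-butyl-4-methylphenol in THF; cold 0.1 M aq HCl to pH 4
Reagents that add atoms: none
Why: In this deprotonation–kinetic reprotonation the planar C1=C6 enolate of 21 takes its proton from the bulky phenol on the open convex face, anti to the dioxolane, which places C6–H cis to C5–H and turns the arm onto the face of the two oxygens (6R), the epimer that alkylation cannot give directly.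

Step 13
Reactants: 22 acid, (4R,5S,6R)
Product: 23 pestallic acid I
Conditions: TFA/H2O (9:1), 0 °C → rt
Reagents that add atoms: none
Why: Aqueous acid hydrolysis removes the acetonide and both silyl ethers in one operation without base, hence without enolate-mediated epimerisation at C6 or elimination at C5, and no stereocentre is touched.

Compound list
1 | 3-iodophenol | Oc1cccc(I)c1 | starting material
2 | (1S,2S)-3-iodocyclohexa-3,5-diene-1,2,5-triol | OC1=C[C@H](O)[C@H](O)C(I)=C1 | intermediate
3 | (4S,5S)-4,5-dihydroxy-3-iodocyclohex-2-en-1-one | O=C1C=C(I)[C@@H](O)[C@@H](O)C1 | intermediate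
4 | (4S,5S)-3-iodo-4,5-(isopropylidenedioxy)cyclohex-2-en-1-one | O=C1C=C(I)[C@H]2OC(C)(C)O[C@H]2C1 | intermediate
5 | (tributylstannyl)methanol | OC[Sn](CCCC)(CCCC)CCCC | starting material
6 | (4R,5S)-3-(hydroxymethyl)-4,5-(isopropylidenedioxy)cyclohex-2-en-1-one | O=C1C=C(CO)[C@H]2OC(C)(C)O[C@H]2C1 | intermediate
7 | (4R,5S)-3-(hydroxymethyl)-2-iodo-4,5-(isopropylidenedioxy)cyclohex-2-en-1-one | O=C1C(I)=C(CO)[C@H]2OC(C)(C)O[C@H]2C1 | intermediate
8 | (4-bromobut-1-yn-1-yl)trimethylsilane | C[Si](C)(C)C#CCCBr | starting material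
9 | (R)-propylene oxide | C[C@@H]1CO1 | starting material
10 | [4-(trimethylsilyl)but-3-yn-1-yl]magnesium bromide | C[Si](C)(C)C#CCC[Mg]Br | intermediate
11 | (R)-7-(trimethylsilyl)hept-6-yn-2-ol | C[C@@H](O)CCCC#C[Si](C)(C)C | intermediate
12 | (R)-hept-6-yn-2-ol | C[C@@H](O)CCCC#C | intermediate
13 | (2R,6E)-7-(tributylstannyl)hept-6-en-2-ol | C[C@@H](O)CCC/C=C/[Sn](CCCC)(CCCC)CCCC | intermediate
14 | (4R,5S)-2-[(1E,6R)-6-hydroxyhept-1-en-1-yl]-3-(hydroxymethyl)-4,5-(isopropylidenedioxy)cyclohex-2-en-1-one | O=C1C(/C=C/CCC[C@@H](C)O)=C(CO)[C@H]2OC(C)(C)O[C@H]2C1 | intermediate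
15 | bis-TBS ether of 14 | O=C1C(/C=C/CCC[C@@H](C)O[Si](C)(C)C(C)(C)C)=C(CO[Si](C)(C)C(C)(C)C)[C@H]2OC(C)(C)O[C@H]2C1 | intermediate
16 | methyl (E)-4-bromo-2-methylbut-2-enoate | COC(=O)/C(C)=C/CBr | starting material
17 | lithium cross-conjugated dienolate of 15 (C1–OLi, C1=C6, C2=C3) | [Li]OC1=C[C@@H]2OC(C)(C)O[C@@H]2C(CO[Si](C)(C)C(C)(C)C)=C1/C=C/CCC[C@@H](C)O[Si](C)(C)C(C)(C)C | intermediate
18 | C6-alkylated methyl ester, (4R,5S,6S), arm trans to C5–O | COC(=O)/C(C)=C/C[C@@H]1C(=O)C(/C=C/CCC[C@@H](C)O[Si](C)(C)C(C)(C)C)=C(CO[Si](C)(C)C(C)(C)C)[C@H]2OC(C)(C)O[C@@H]12 | intermediate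
19 | trimethylstannyl ester corresponding to 18 | C[Sn](C)(C)OC(=O)/C(C)=C/C[C@@H]1C(=O)C(/C=C/CCC[C@@H](C)O[Si](C)(C)C(C)(C)C)=C(CO[Si](C)(C)C(C)(C)C)[C@H]2OC(C)(C)O[C@@H]12 | intermediate
20 | protected acid, (4R,5S,6S), arm trans to C5–O | OC(=O)/C(C)=C/C[C@@H]1C(=O)C(/C=C/CCC[C@@H](C)O[Si](C)(C)C(C)(C)C)=C(CO[Si](C)(C)C(C)(C)C)[C@H]2OC(C)(C)O[C@@H]12 | intermediate
21 | dilithium carboxylate–enolate of 20 (C1–OLi, C1=C6) | [Li]OC(=O)/C(C)=C/CC1=C(O[Li])C(/C=C/CCC[C@@H](C)O[Si](C)(C)C(C)(C)C)=C(CO[Si](C)(C)C(C)(C)C)[C@H]2OC(C)(C)O[C@@H]12 | intermediate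
22 | protected acid, (4R,5S,6R), arm cis to C5–O | OC(=O)/C(C)=C/C[C@H]1C(=O)C(/C=C/CCC[C@@H](C)O[Si](C)(C)C(C)(C)C)=C(CO[Si](C)(C)C(C)(C)C)[C@H]2OC(C)(C)O[C@@H]12 | intermediate
23 | pestallic acid I | C/C(=C\C[C@H]1C(=O)C(/C=C/CCC[C@@H](C)O)=C(CO)[C@@H](O)[C@H]1O)C(=O)O | target

Total step count: 13. Longest linear sequence: 10 steps (steps 1–4 and 8–13, from 3-iodophenol).

Steps most likely to fail

Step 12 (kinetic reprotonation). The small proton may show poor facial selectivity. Proton return from the amine bound to the enolate may blur that selectivity. The tetrasubstituted enolate may also lose the C5 oxygen by β-elimination and then aromatise. The fallback replaces proton transfer by hydrogen-atom transfer from a bulky donor. It sets out from 20. The same dianion 21 is trapped at −78 °C with PhSeCl, which should enter on the convex face and push the arm onto the dioxolane face, giving the α-phenylselanyl ketone acid F1. Radical deselenation (Bu3SnH, Et3B/air, toluene, −78 °C) then passes through the planar C6 α-keto radical. This radical should abstract hydrogen from the large stannane on the convex face, and the route is rejoined at 22.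

Step 10 (C6 alkylation). The dienolate may add in conjugate fashion to the bromo-enoate with cyclopropane closure in place of SN2 displacement. Slow alkylation may also give the enolate time for β-elimination of the C5 oxygen. The fallback builds the arm in two stages with an electrophile that is no Michael acceptor. It sets out from 15. Dienolate 17 is alkylated with allyl bromide, which is faster and offers only the SN2 pathway, to give the C6-allyl ketone F2 with the allyl group trans to C5–O. Cross-metathesis of the terminal alkene with excess methyl methacrylate (Hoveyda–Grubbs second-generation catalyst, CH2Cl2, 40 °C) should form the (E)-trisubstituted enoate, and the route is rejoined at 18.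

Step 13 (global deprotection). The exposure to strong acid that the secondary silyl ether needs may drive several side processes. These are dehydration toward a phenol, ionisation at the allylic C4, and acid-catalysed enolisation that erodes C6. The fallback stages the deprotection so that each group falls under its mildest conditions. It sets out from 22. Pyridine-buffered HF·pyridine (THF, 0 °C) removes both silyl groups to give the dihydroxy acetonide acid F3. The acetonide alone is then hydrolysed with 70% aqueous acetic acid at 35 °C, and the route is rejoined at 23.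

Further compounds
F1 | step 12 | (2E)-4-{(4R,5R,6S)-2-[(1E,6R)-6-(TBSO)hept-1-enyl]-3-(TBSOCH2)-4,5-(isopropylidenedioxy)-1-oxo-6-(phenylselanyl)cyclohex-2-en-6-yl}-2-methylbut-2-enoic acid (PhSe on the convex face, arm on the dioxolane face) | OC(=O)/C(C)=C/C[C@@]1([Se]c3ccccc3)C(=O)C(/C=C/CCC[C@@H](C)O[Si](C)(C)C(C)(C)C)=C(CO[Si](C)(C)C(C)(C)C)[C@H]2OC(C)(C)O[C@@H]12
F2 | step 10 | (4R,5S,6S)-6-allyl-2-[(1E,6R)-6-(TBSO)hept-1-enyl]-3-(TBSOCH2)-4,5-(isopropylidenedioxy)cyclohex-2-en-1-one | C=CC[C@@H]1C(=O)C(/C=C/CCC[C@@H](C)O[Si](C)(C)C(C)(C)C)=C(CO[Si](C)(C)C(C)(C)C)[C@H]2OC(C)(C)O[C@@H]12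
F3 | step 13 | (2E)-4-{(4R,5S,6R)-2-[(1E,6R)-6-hydroxyhept-1-enyl]-3-(hydroxymethyl)-4,5-(isopropylidenedioxy)-1-oxocyclohex-2-en-6-yl}-2-methylbut-2-enoic acid | OC(=O)/C(C)=C/C[C@H]1C(=O)C(/C=C/CCC[C@@H](C)O)=C(CO)[C@H]2OC(C)(C)O[C@@H]12
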